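Target ring atoms (labels kept for all intermediates): C1 (CMeCl), C2, C3 (quaternary; methyl and bromovinyl carbon C7), C4 (CHBr), C5, C6 (CHCl). Everything rests on forming C2–C3 and C4–Br in one operation: a bromonium ion on the C3=C4 alkene of a cycloheptadienol triggers a 1,2-shift of ring carbon C2 from carbinol C7 to C3, contracting the seven-membered ring to the cyclohexene, releasing C7 as the aldehyde and setting C3 and C4. The step exploits the cis relationship between the C4 bromine and C7 on the six-membered ring, beside quaternary C3. Its precursor is (6R)-6-hydroxy-5-methylcyclohepta-1,4-dien-1-yl triflate, whose enol triflate alkene resists bromine.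

Key step: step 6

Step 1
Reactants: 1 hex-5-en-2-one; 2 methacrolein
Product: 5 (3R)-3-hydroxy-2-methylnona-1,8-dien-5-one, via boron enolate 3 (not isolated), via boron aldolate 4 (not isolated)
Conditions: (−)-Ipc2BCl (from (+)-α-pinene), Et3N, Et2O, 0 °C; then 2, −78 to −20 °C; H2O2, MeOH, pH 7 buffer
Reagents that add atoms: none
Why: Boron aldol reaction in which the chloroborane and the amine enolise the methyl ketone on its methyl side and the diisopinocampheylboron enolate 3 of this antipode adds to the Re face of the enal, which should set the carbinol carbon (later C7) as R.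

Step 2
Reactants: 5 (3R)-3-hydroxy-2-methylnona-1,8-dien-5-one
Product: 6 (3R)-2-methyl-3-[(triethylsilyl)oxy]nona-1,8-dien-5-one
Conditions: Et3SiCl, imidazole, CH2Cl2, 0 to 25 °C
Reagents that add atoms: chlorotriethylsilane, CC[Si](Cl)(CC)CC
Why: Silyl ether protection of the secondary alcohol, so that the base of step 4 meets no hydroxyl proton and the aldol cannot revert, with no stereocentre affected.

Step 3
Reactants: 6 (3R)-2-methyl-3-[(triethylsilyl)oxy]nona-1,8-dien-5-one
Product: 7 (3R)-4-methyl-3-[(triethylsilyl)oxy]cyclohept-4-en-1-one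
Conditions: second-generation Grubbs catalyst RuCl2(=CHPh)(PCy3)(H2IMes) (cat.), CH2Cl2 (dilute), 40 °C
Reagents that add atoms: none
Why: Ring-closing metathesis joins the monosubstituted and the 1,1-disubstituted alkene with loss of ethene, closing the seven-membered ring and forming the trisubstituted C3=C4 alkene, a task this N-heterocyclic carbene ruthenium catalyst handles routinely.

Step 4
Reactants: 7 (3R)-4-methyl-3-[(triethylsilyl)oxy]cyclohept-4-en-1-one
Product: 9 (6R)-5-methyl-6-[(triethylsilyl)oxy]cyclohepta-1,4-dien-1-yl trifluoromethanesulfonate, via lithium enolate 8 (not isolated)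
Conditions: LiN(iPr)2, THF, −78 °C; PhNTf2, −78 to 0 °C
Reagents that add atoms: N-phenylbis(trifluoromethanesulfonimide), O=S(=O)(N(c1ccccc1)S(=O)(=O)C(F)(F)F)C(F)(F)F
Why: Kinetic enolate formation and O-sulfonylation (enol triflate synthesis), in which the hindered amide removes a proton from the less encumbered C6 methylene, away from the silyloxy-bearing C7, and PhNTf2 traps lithium enolate 8 on oxygen, leaving C2 as the sp3 carbon that must later migrate.

Step 5
Reactants: 9 (6R)-5-methyl-6-[(triethylsilyl)oxy]cyclohepta-1,4-dien-1-yl trifluoromethanesulfonate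
Product: 10 (6R)-6-hydroxy-5-methylcyclohepta-1,4-dien-1-yl trifluoromethanesulfonate
Conditions: HF·pyridine, pyridine, THF, 0 to 25 °C
Reagents that add atoms: none
Why: Desilylation with buffered hydrogen fluoride frees the C7 hydroxyl without harm to the enol triflate or the skipped diene and without touching the stereocentre.

Step 6
Reactants: 10 (6R)-6-hydroxy-5-methylcyclohepta-1,4-dien-1-yl trifluoromethanesulfonate; 11 N-bromosuccinimide
Product: 13 (4S,5S)-4-bromo-5-formyl-5-methylcyclohex-1-en-1-yl trifluoromethanesulfonate, via bromonium ion 12 (not isolated)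
Conditions: NBS, CH2Cl2, −40 to 0 °C, dark
Reagents that add atoms: N-bromosuccinimide (11), O=C1CCC(=O)N1Br
Why: Proposed new method: NBS should form bromonium ion 12 only on the electron-rich C3=C4 alkene, on the exposed face of the cycloheptadiene chair that is also the face of the pseudoaxial C7 hydroxyl, and this ion is opened at tertiary C3 by the antiperiplanar C7–C2 ring bond with assistance from the oxygen lone pair, so that C7 ends as the aldehyde; the closest known reaction types are halonium-induced semipinacol rearrangements of allylic alcohols and Lewis-acid ring contractions of cyclic 2,3-epoxy alcohols. The six-membered ring is closed by this 1,2-alkyl shift (C2–C3 forms as C7–C2 breaks, a ring contraction and not an exo or endo cyclisation). C4 is fixed by the face that bromine takes and C3 by the migration on the opposite face, so anti addition across the cis ring alkene leaves bromine and the formyl carbon on the same face, and the absolute sense of both centres is dictated by the C7 carbinol stereocentre before it is erased. The step needs site selectivity (the triflate-bearing alkene is deactivated and should stay untouched), carbon instead of hydride migration (in the cycloheptene chair the C7–C2 bond stands almost parallel to the C3 p orbital whereas C7–H lies close to the alkene plane) and a single reacting conformer (A(1,2) strain with the C3 methyl keeps the hydroxyl pseudoaxial, where it can also hydrogen-bond to the brominating agent).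

Step 7
Reactants: 13 (4S,5S)-4-bromo-5-formyl-5-methylcyclohex-1-en-1-yl trifluoromethanesulfonate
Product: 14 (1S,6S)-6-bromo-1,3-dimethylcyclohex-3-ene-1-carbaldehyde
Conditions: MeZnCl, Pd(PPh3)4 (cat.), THF, 25 to 45 °C
Reagents that add atoms: methylzinc chloride, C[Zn]Cl
Why: Negishi cross-coupling in which zerovalent palladium inserts into the C1–O bond of the enol triflate and methyl is delivered from zinc, while the hindered, non-enolisable aldehyde and the secondary alkyl bromide are left alone by the mild organozinc reagent.

Step 8
Reactants: 14 (1S,6S)-6-bromo-1,3-dimethylcyclohex-3-ene-1-carbaldehyde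
Product: 15 (4S,5S)-4-bromo-5-[(E)-2-bromoethenyl]-1,5-dimethylcyclohex-1-ene
Conditions: CrBr2, CHBr3, THF, 25 to 50 °C
Reagents that add atoms: bromoform, BrC(Br)Br
Why: Takai olefination in which the geminal dichromium species generated from bromoform adds to the aldehyde and eliminates to the (E)-bromoalkene, the bromide salt of chromium being chosen so that no chloroalkene arises by halide exchange.

Step 9
Reactants: 15 (4S,5S)-4-bromo-5-[(E)-2-bromoethenyl]-1,5-dimethylcyclohex-1-ene
Product: 16 (1R,3S,4S,6S)-4-bromo-3-[(E)-2-bromoethenyl]-1,3-dimethyl-7-oxabicyclo[4.1.0]heptane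
Conditions: mCPBA, CH2Cl2, 0 °C
Reagents that add atoms: 3-chloroperbenzoic acid, OOC(=O)c1cccc(Cl)c1
Why: Prilezhaev epoxidation in which the peracid selects the electron-rich trisubstituted C1=C6 alkene over the bromoalkene and should approach the ring face that carries the C3 methyl, away from the C4 bromine and the C3 bromoethenyl group, which places the epoxide oxygen trans to both.

Step 10
Reactants: 16 (1R,3S,4S,6S)-4-bromo-3-[(E)-2-bromoethenyl]-1,3-dimethyl-7-oxabicyclo[4.1.0]heptane
Product: 17 (1S,2S,4S,5S)-5-bromo-4-[(E)-2-bromoethenyl]-2-chloro-2,4-dimethylcyclohexan-1-ol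
Conditions: HCl (Et2O solution), CH2Cl2, −40 to 0 °C
Reagents that add atoms: hydrogen chloride, Cl
Why: Acid-promoted epoxide opening in which chloride enters at the tertiary, cation-stabilising C1 with inversion in a trans-diaxial (Fürst–Plattner) sense, which sets the C1 chloride cis to the bromoethenyl group and leaves the C6 hydroxyl on the opposite face.

Step 11
Reactants: 17 (1S,2S,4S,5S)-5-bromo-4-[(E)-2-bromoethenyl]-2-chloro-2,4-dimethylcyclohexan-1-ol
Product: 19 (1S,2S,4R,5S)-2-bromo-1-[(E)-2-bromoethenyl]-4,5-dichloro-1,5-dimethylcyclohexane, via alkoxyphosphonium chloride 18 (not isolated)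
Conditions: PPh3, NCS, THF, 0 to 50 °C
Reagents that add atoms: N-chlorosuccinimide, O=C1CCC(=O)N1Cl
Why: Appel-type deoxychlorination in which the hydroxyl becomes alkoxyphosphonium salt 18 and chloride displaces it in an SN2 reaction with inversion at C6, the way trans-2-chlorocyclohexanols give cis-1,2-dichlorides, so that both chlorines end on the face of the bromine and the bromoethenyl group.

Compound list

1 | hex-5-en-2-one | CC(=O)CCC=C | starting material
2 | methacrolein (2-methylprop-2-enal) | CC(=C)C=O | starting material
3 | boron enolate: hexa-1,5-dien-2-yl diisopinocampheylborinate (Ipc groups from (+)-α-pinene; not isolated) | C=CCCC(=C)OB([C@@H]1C[C@@H]2C[C@H]([C@H]1C)C2(C)C)[C@@H]1C[C@@H]2C[C@H]([C@H]1C)C2(C)C | intermediate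
4 | boron aldolate: diisopinocampheylborinate ester of 5 (not isolated) | C=C(C)[C@H](OB([C@@H]1C[C@@H]2C[C@H]([C@H]1C)C2(C)C)[C@@H]1C[C@@H]2C[C@H]([C@H]1C)C2(C)C)CC(=O)CCC=C | intermediate
5 | (3R)-3-hydroxy-2-methylnona-1,8-dien-5-one | C=C(C)[C@H](O)CC(=O)CCC=C | intermediate
6 | (3R)-2-methyl-3-[(triethylsilyl)oxy]nona-1,8-dien-5-one | C=C(C)[C@H](O[Si](CC)(CC)CC)CC(=O)CCC=C | intermediate
7 | (3R)-4-methyl-3-[(triethylsilyl)oxy]cyclohept-4-en-1-one | O=C1C[C@@H](O[Si](CC)(CC)CC)C(C)=CCC1 | intermediate
8 | lithium enolate of 7: lithium (6R)-5-methyl-6-[(triethylsilyl)oxy]cyclohepta-1,4-dien-1-olate (not isolated) | [Li]OC1=CCC=C(C)[C@H](O[Si](CC)(CC)CC)C1 | intermediate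
9 | (6R)-5-methyl-6-[(triethylsilyl)oxy]cyclohepta-1,4-dien-1-yl trifluoromethanesulfonate | CC[Si](CC)(CC)O[C@@H]1CC(OS(=O)(=O)C(F)(F)F)=CCC=C1C | intermediate
10 | (6R)-6-hydroxy-5-methylcyclohepta-1,4-dien-1-yl trifluoromethanesulfonate (key-step precursor) | O[C@@H]1CC(OS(=O)(=O)C(F)(F)F)=CCC=C1C | intermediate
11 | N-bromosuccinimide | O=C1CCC(=O)N1Br | starting material
12 | bromonium ion of 10 (bromine bridging C3 and C4 on the hydroxyl face; succinimide anion as counter-ion; not isolated) | O[C@@H]1CC(OS(=O)(=O)C(F)(F)F)=CC[C@@H]2[Br+][C@]12C.O=C1CCC(=O)[N-]1 | intermediate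
13 | (4S,5S)-4-bromo-5-formyl-5-methylcyclohex-1-en-1-yl trifluoromethanesulfonate (bromine cis to formyl; key-step product) | FC(F)(F)S(=O)(=O)OC1=CC[C@H](Br)[C@](C)(C=O)C1 | intermediate
14 | (1S,6S)-6-bromo-1,3-dimethylcyclohex-3-ene-1-carbaldehyde | CC1=CC[C@H](Br)[C@](C)(C=O)C1 | intermediate
15 | (4S,5S)-4-bromo-5-[(E)-2-bromoethenyl]-1,5-dimethylcyclohex-1-ene | CC1=CC[C@H](Br)[C@](C)(/C=C/Br)C1 | intermediate
16 | (1R,3S,4S,6S)-4-bromo-3-[(E)-2-bromoethenyl]-1,3-dimethyl-7-oxabicyclo[4.1.0]heptane (epoxide oxygen trans to bromine and bromoethenyl) | C[C@@]12C[C@@](C)(/C=C/Br)[C@@H](Br)C[C@@H]1O2 | intermediate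
17 | (1S,2S,4S,5S)-5-bromo-4-[(E)-2-bromoethenyl]-2-chloro-2,4-dimethylcyclohexan-1-ol | C[C@]1(Cl)C[C@@](C)(/C=C/Br)[C@@H](Br)C[C@@H]1O | intermediate
18 | alkoxyphosphonium chloride of 17 (not isolated) | C[C@]1(Cl)C[C@@](C)(/C=C/Br)[C@@H](Br)C[C@@H]1O[P+](c1ccccc1)(c1ccccc1)c1ccccc1.[Cl-] | intermediate
19 | (1S,2S,4R,5S)-2-bromo-1-[(E)-2-bromoethenyl]-4,5-dichloro-1,5-dimethylcyclohexane | C[C@]1(Cl)C[C@@](C)(/C=C/Br)[C@@H](Br)C[C@H]1Cl | target

Total step count: 11
Longest linear sequence: 11 steps (1 and 2 to 19)

Steps most likely to fail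

Step 6. The stereochemical relay may be lost if the ring-flipped chair reacts (which would pass on the opposite absolute sense). The bromonium ion may also be captured by an outside nucleophile, or the allylic alcohol oxidised, before the shift. The fallback sets out from 10 and comes back at 13, using known operations only. Hydroxyl-directed epoxidation (VO(acac)2, tBuOOH, CH2Cl2) should give the syn-epoxy alcohol (1S,6R,7R)-6-hydroxy-7-methyl-8-oxabicyclo[5.1.0]oct-3-en-4-yl trifluoromethanesulfonate F1, whose oxygen sits on the required face by configuration and not by conformation. ZnBr2 in CH2Cl2 then brings about the established ring contraction of a 2,3-epoxy alcohol to the hydroxy aldehyde (4S,5R)-5-formyl-4-hydroxy-5-methylcyclohex-1-en-1-yl trifluoromethanesulfonate F2, with C3 as in 13 and oxygen at C4 cis to formyl; a misaligned conformer would give a separable ketone by hydride shift and not the antipode. Because SN2 displacement beside quaternary C3 is not viable, hydroxyl is exchanged for bromine with retention. Quinoline-8-sulfonyl chloride and pyridine give the sulfonate (4S,5R)-5-formyl-5-methyl-4-[(quinolin-8-ylsulfonyl)oxy]cyclohex-1-en-1-yl trifluoromethanesulfonate F3. TiBr4 (CH2Cl2, −78 °C) then delivers bromide from the front through the chelated leaving group and returns the route to 13.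

Step 11. Elimination toward C5, or participation of the antiperiplanar C1 chlorine (which would give the trans-dichloride), may take the place of clean SN2 inversion at the hindered C6. The fallback sets out from alkene 15 and comes back at 19, with selenium in place of oxygen as the relay. PhSeSePh (cat.), BnEt3NCl, N-fluoropyridinium tetrafluoroborate and Me3SiCl in MeCN should effect a syn-dichlorination: anti chloroselenylation puts selenium on the face of the C3 methyl and chloride at tertiary C1, and chloride then displaces the oxidised, tetravalent selenium at C6 with inversion. This bypasses 16 and 17 and makes no new compound (F0).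

Step 1. Enantiofacial control in the aldol addition may be incomplete, which would carry the antipode through the whole sequence.

Further compounds

F1 | step 6 | (1S,6R,7R)-6-hydroxy-7-methyl-8-oxabicyclo[5.1.0]oct-3-en-4-yl trifluoromethanesulfonate | O[C@@H]1CC(OS(=O)(=O)C(F)(F)F)=CC[C@@H]2O[C@]12C
F2 | step 6 | (4S,5R)-5-formyl-4-hydroxy-5-methylcyclohex-1-en-1-yl trifluoromethanesulfonate | FC(F)(F)S(=O)(=O)OC1=CC[C@H](O)[C@](C)(C=O)C1
F3 | step 6 | (4S,5R)-5-formyl-5-methyl-4-[(quinolin-8-ylsulfonyl)oxy]cyclohex-1-en-1-yl trifluoromethanesulfonate | FC(F)(F)S(=O)(=O)OC1=CC[C@H](OS(=O)(=O)c2cccc3cccnc23)[C@](C)(C=O)C1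
F0 | step 11 | none | none
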